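(Readings and results are calculated with made-up constants; noise was put on by code.)

A small charge of starting material should run down on one clock, so for north-east I want its half-life and not a rate.

| flask | starting material | second substrate | free enzyme | remark | time |
|---|---|---|---|---|---|
| theta | 0.20 M (in portions, 2) | 0.072 M | 46 µM | run made earlier; portions every 1.5 h |  |
| beta | 0.20 M (in portions, 2) | 0.17 M | 46 µM | run made earlier; portions every 1.5 h |  |
| delta | 0.12 M (in portions, 2) | 0.10 M | 46 µM | run made earlier; portions every 1.5 h |  |
| south-east | 0.20 M (in portions, 2) | 0.100 M | 46 µM | the portions of starting material follow each other after 1.5 h, the first at the start | 5.0 h |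
| north-east | 0.050 M | 0.200 M | 46 µM | everything together at the start | 5.0 h |

| run | time / h | target / % |
|---|---|---|
| theta | 0.417 | 1.6 |
| theta | 1.00 | 4.1 |
| theta | 2.00 | 7.8 |
| theta | 5.00 | 19.1 |
| beta | 1.33 | 5.7 |
| beta | 2.50 | 9.2 |
| beta | 4.00 | 14.1 |
| beta | 5.00 | 17.5 |
| delta | 0.417 | 1.6 |
| delta | 1.00 | 5.8 |
| delta | 2.00 | 9.8 |
| delta | 5.00 | 22.6 |

(scatter of a reading: 0.5 percentage points)

- which of the two ends with the higher amount of target, in percent of the starting material charged ("neither" if they lie within 2 percentage points) (south-east / north-east / neither)
- target at the end, in percent of the starting material charged, south-east
- target at the end, in percent of the starting material charged, north-east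

- the analysis behind the earlier runs scatters by 0.5 percentage points, standard deviation
- steps that have been proposed: second substrate + target -> over-reaction product; first complex -> loaded enzyme + first product; second complex -> free enzyme + target; second substrate + loaded enzyme <-> second complex; free enzyme <-> dormant form; starting material + free enzyme <-> first complex

Delta, at a mean [starting material] of about 0.0884 M, makes target at 5.42 mM/h. Theta, at about 0.151 M, makes 7.64 mM/h. Dividing what is held by that rate gives a lifetime of the starting material: 16.3 h in delta and 19.8 h in theta, longer in the fuller flask. Run that straight line back to an empty flask and the lifetime is 11.4 h, which makes 7.92 h the pseudo-first-order half-life, the time in which a thin charge falls to half under this much enzyme.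

But north-east is not empty, and at its 0.050 M the line stands higher. Against that, target counts what survives, so both readings understate what the starting material loses. The two errors pull opposite ways, and I keep the figure. By this reckoning north-east runs 0.631 half-lives in 5.0 h, leaving 64.6% and turning over 35.4%.

That is a conversion, and target is a different count. Theta ends 1.6 percentage points above beta, though beta holds more second substrate. Read as over-reaction, that gap gives target a half-life of 9.71 h at north-east's [second substrate]. The gap is just 2.26 times its own scatter, so this is weak. I take target to live on average half the run, so I reckon that 83.7% survives and I commit to 29.6% for north-east, perhaps less. South-east lies between theta and beta in second substrate, so I take their mean, 18.3%, and north-east ends higher.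

The forecast also names north-east, with 18.7% (17.3% to 20.2%) for south-east and 38% (28% to 48%) for north-east, above my figure, its conversion taken “less a few mM over-reacted”.

The simulation gives 18.8% for south-east and 25.5% for north-east, so north-east ends higher.

    second substrate + target → over-reaction product (k = 2.10 × 10⁻⁴ /M/s)
    first complex → loaded enzyme + first product (k = 0.140 /s)
    second complex → free enzyme + target (k = 0.850 /s)
    second substrate + loaded enzyme ⇌ second complex (K = 26.0 /M, k = 140 /M/s)
    free enzyme ⇌ dormant form (K = 1.50, k = 4.70 × 10⁻⁵ /s)
    starting material + free enzyme ⇌ first complex (K = 7.20 /M, k = 16.0 /M/s)

North-east keeps 63% of its starting material unbound at 5.00 h, against the 64.6% that 7.92 h gave. North-east run without the back reaction of first complex to starting material + free enzyme ends at 68.9% target instead of 25.5%, so that back reaction, worth 43 points, is the main reason for the low figure in north-east. Scaled to the neighbour flask with 1.2 × 10⁻⁴ M of free enzyme, the half-life becomes 3.04 h and leaves 31.9%; that flask holds 28% of its starting material.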